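**Analysis of the target**

The target 20 is an isoflavone: a 4H-chromen-4-one (rings A and C, atoms O1 to C8a) with free hydroxyls at C5 and C7, and at C3 a pentasubstituted benzene (ring B, primed atoms). Ring B carries prenyl at C2', methoxy at C3', hydroxyl at C4', prenyl at C5' and one hydrogen at C6'. The molecule has no stereocentre and its two trisubstituted alkenes have no geometry, so the problems are regiochemistry and functional-group tolerance. The sensitive groups are the prenyl alkenes, which do not survive hydrogenation, strong electrophiles or strong acid, and the three phenols; the C5' prenyl lies ortho to the C4' hydroxyl and can close to a 2,2-dimethylchroman under acid. The hard points are the contiguous C1'–C5' substitution of ring B, with C2' wedged between the ring C attachment and the methoxy-bearing C3', the distinction of O3' (methyl) from O4' (free), and the crowding an ortho prenyl puts on any bond formed next to C1'. The plan rests on the fact that C4 (bonded to ring A) and C3 (bonded to ring B) can both be traced back to carbonyl carbons, an aldehyde on ring A and the aryl ketone of ring B, held together through O1 and C2 as an aryloxymethyl ketone. Joining two carbonyl carbons requires polarity inversion at one of them, and a carbene catalyst does this at the aldehyde without strong acid or base. The one stereocentre the route creates (C3 of the chromanone 17) is transient and is removed by dehydration.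

**Retrosynthetic reasoning**

20 from 19. The three phenols are unmasked last by cutting the O–CH2 bonds of three methoxymethyl acetals. Free phenols would interfere with the enolate, Grignard and carbene steps; the acetal survives base, organometallics, palladium and 130 °C and leaves by acetal exchange in acidic methanol.

19 from 17. The C2=C3 double bond is traced to a C3 hydroxyl and a C2 hydrogen. The only β-hydrogens of the tertiary carbinol 17 are on C2, so dehydration can give only the chromone, and the C3 stereocentre disappears.

17 from 16 (key disconnection). The C3–C4 bond is cut. This divides the molecule into two aromatic halves joined only by an ether, so the synthesis becomes convergent. Cutting C3–C1' instead would need a cross-coupling at a doubly ortho-substituted aryl carbon, and cutting C4–C4a would need Friedel–Crafts acylation, which the prenyl groups do not tolerate. The forward step must turn the ring A formyl carbon of 16 into an acyl anion equivalent that adds to the tethered ketone.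

16 from 13 and 15. The O1–C2 bond is an aryl alkyl ether next to a ketone. Phenoxide alkylation with the bromo ketone 13 forms it under mild base, with the ring A aldehyde already in place in 15.

15 from 14. Two of the three phenols of 14 are protected; the third is left free because it is hydrogen-bonded to the formyl group and reacts last.

13 from 11, 10 and 9. The bromoacetyl group is traced to the formyl group of 9: bromination at the only enolisable carbon of ketone 11 through its silyl enol ether 12, oxidation of carbinol 10, and addition of a methyl Grignard reagent to 9. The aldehyde is kept this long because the small formyl group serves the ring B chemistry better than an acetyl group would.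

9 from 8. The C5'–CH2 bond is cut next to a bromine-bearing carbon. That bromine is present in the purchased material 1, so a palladium-catalysed coupling with a prenyl stannane places the second prenyl group with no regiochemical question.

8 from 7, 5, 2 and 4. The C2'–CH2 bond is the most hindered C–C bond of ring B and is best formed intramolecularly. A [3,3] shift from O3' in the tertiary allyl ether 5 delivers the carbon to C2', the only free ortho position, and allyl inversion turns the 1,1-dimethylallyl group into a linear prenyl group (via dienone 6). The phenol 7 set free is then methylated to 8, which fixes the O3'/O4' distinction. Ether 5 comes from phenol 2 and carbonate 4 by palladium-catalysed O-allylation.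

2 from 1, and 4 from 3. O4' of catechol 1 is the more acidic oxygen (para to formyl, ortho to bromine) and is protected first, which differentiates the two oxygens at the outset. Carbonate 4 is the activated form of the tertiary allylic alcohol 3.

**Alternatives that were turned down**

Alternative 1: Both aryl–CH2 bonds of ring B are cut at once and traced to the two oxygens of the catechol bis(tertiary allyl) ether A2. Heating A2 would move both groups to the neighbouring ring carbons to give the diprenyl catechol aldehyde A1; no ring closes.
- For: two C–C bonds form in one operation, regiochemistry and linear prenyl geometry are fixed by the [3,3] mechanism, and the starting materials are cheap.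
- Against: A2 needs two tertiary ethers on adjacent oxygens, and the second etherification is crowded. Tertiary aryl ethers lose isoprene on heating, most easily the one on O4', whose phenoxide is stabilised by the para formyl group. A1 is a free, oxidation-prone catechol flanked by two prenyl groups, whose two oxygens must still be told apart. The idea also says nothing about ring C.
- Comparison: it reaches the ring B aldehyde about two steps sooner than the sequence 1 to 9, and on that point it is stronger. The chosen route uses the same sigmatropic logic for C2' only, on a mono-ether with one open ortho site. It takes the C5' carbon from a bromine already in 1 and differentiates O4' in step 1. It gives certainty in place of brevity.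

Alternative 2: Each prenyl group is cut at its CH2–CH= bond. The bis(bromomethyl) isoflavone triacetate A4, made by benzylic bromination of the dimethyl isoflavone triacetate A6, would couple twice with the vinyl stannane A5 under a zerovalent palladium catalyst to give the diprenyl isoflavone triacetate A3.
- For: the alkenes appear last, so the isoflavone construction runs without them, and the para-dimethyl pattern is easy to buy.
- Against: the radical bromination of A6 must hit each aryl methyl once and spare the acetate and methoxy groups. A4 is a bis-benzylic bromide on an acetoxy-bearing ring and is prone to solvolysis. Two couplings must both succeed on the most advanced intermediate. Each prenyl group costs three operations. The C3–C1' or C3–C4 construction of the hindered isoflavone is still undefined.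
- Comparison: it is stronger in sparing the prenyl groups from the middle of the synthesis; the chosen route carries them through nine steps, including a bromination. In return the chosen route is convergent, joins its halves by an SN2 reaction and closes ring C catalytically near neutrality, so the late steps are not stoichiometric metal couplings.

Alternative 3: Ring A is cut at C4a–C8a and unfolded into a polyketide chain masked as the 4-hydroxy-2-pyrone A8. A magnesium alkoxide in methanol would open A8 to the triketo ester A9, whose C6 carbanion attacks the C1 ester to give the 2,4,6-trihydroxyphenyl benzyl ketone A7.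
- For: ring A needs no protecting groups, and A7 is the classical deoxybenzoin from which one-carbon insertion gives an isoflavone with no dehydration step.
- Against: A8 must first be built by acylating a pyrone dianion with a ring B arylacetic ester, which means homologating the ring B aldehyde and using strong base. A9 has four acidic methylenes, including the benzylic one, and can close by aldol instead of Claisen condensation or revert to the pyrone. The ring it builds, a phloroglucinol, is a commercial aromatic.
- Comparison: its endgame from A7 is stronger than a benzoin closure followed by dehydration. The chosen route buys ring A as 14, protects it in one step and spends its risk on a single C–C bond whose chemoselectivity is fixed by the tether.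

Key step: step 12

Remark on the chemistry: 1, tributyl(3-methylbut-2-enyl)stannane, the Burgess reagent and the triazolium salt of step 12 are taken as purchased.

Step 1
Reactants: 1 3-bromo-4,5-dihydroxybenzaldehyde
Product: 2 3-bromo-5-hydroxy-4-(methoxymethoxy)benzaldehyde
Conditions: MOMCl (1.05 equiv), K2CO3 (1.1 equiv), acetone, 0 °C → rt
Reagents that add atoms: chloromethyl methyl ether, COCCl
Why: The hydroxyl para to the formyl group and ortho to bromine is the most acidic, so with one equivalent of base only that phenoxide forms and is O-alkylated (regioselective Williamson-type protection of a catechol aldehyde).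

Step 2
Reactants: 3 2-methylbut-3-en-2-ol
Product: 4 tert-butyl 2-methylbut-3-en-2-yl carbonate
Conditions: n-BuLi, THF, 0 °C; Boc2O, 0 °C → rt
Reagents that add atoms: di-tert-butyl dicarbonate, CC(C)(C)OC(=O)OC(=O)OC(C)(C)C
Why: The lithium alkoxide of the tertiary alcohol is acylated by the dicarbonate (alkoxide acylation), giving the activated allylic carbonate.

Step 3
Reactants: 2 3-bromo-5-hydroxy-4-(methoxymethoxy)benzaldehyde; 4 tert-butyl 2-methylbut-3-en-2-yl carbonate
Product: 5 3-bromo-4-(methoxymethoxy)-5-[(2-methylbut-3-en-2-yl)oxy]benzaldehyde
Conditions: Pd(PPh3)4 (3 mol%), THF, 0 → 15 °C, stopped at full conversion of 2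
Reagents that add atoms: none
Why: Decarboxylative Tsuji–Trost O-allylation: zerovalent palladium ionises 4 to a 1,1-dimethylallyl palladium cation and tert-butoxide, which deprotonates the phenol, and the phenoxide attacks the more substituted allyl terminus to give the tertiary ether as kinetic product. Oxidative addition into the aryl bromide should be negligible at this temperature.

Step 4
Reactants: 5 3-bromo-4-(methoxymethoxy)-5-[(2-methylbut-3-en-2-yl)oxy]benzaldehyde
Product: 7 5-bromo-3-hydroxy-4-(methoxymethoxy)-2-(3-methylbut-2-enyl)benzaldehyde, via Claisen dienone 6 (not isolated)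
Conditions: PhNEt2, 130 °C
Reagents that add atoms: none
Why: Aromatic Claisen rearrangement: the [3,3] shift can only reach the single free ortho carbon (the other ortho position carries the acetal oxygen), allyl inversion converts the 1,1-dimethylallyl group into linear prenyl, and dienone 6 tautomerises to the phenol. Tertiary allyl aryl ethers rearrange well below the temperature needed for primary ones, which the acetal and aldehyde tolerate.

Step 5
Reactants: 7 5-bromo-3-hydroxy-4-(methoxymethoxy)-2-(3-methylbut-2-enyl)benzaldehyde
Product: 8 5-bromo-3-methoxy-4-(methoxymethoxy)-2-(3-methylbut-2-enyl)benzaldehyde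
Conditions: MeI, K2CO3, DMF, rt
Reagents that add atoms: iodomethane, CI
Why: Williamson O-methylation of the only free phenol; the small electrophile reaches the flanked oxygen, and the basic conditions cannot cyclise the phenol onto the neighbouring prenyl group.

Step 6
Reactants: 8 5-bromo-3-methoxy-4-(methoxymethoxy)-2-(3-methylbut-2-enyl)benzaldehyde
Product: 9 3-methoxy-4-(methoxymethoxy)-2,5-bis(3-methylbut-2-enyl)benzaldehyde
Conditions: Bu3SnCH2CH=CMe2 (1.5 equiv), Pd(PPh3)4 (5 mol%), DMF, 95 °C
Reagents that add atoms: tributyl(3-methylbut-2-enyl)stannane, CCCC[Sn](CCCC)(CCCC)CC=C(C)C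
Why: Stille coupling of an aryl bromide with one free ortho position; the prenyl palladium intermediate reductively eliminates at its unsubstituted CH2 terminus, so the linear prenyl arene is expected. The aldehyde, the acetal and the first prenyl group are inert.

Step 7
Reactants: 9 3-methoxy-4-(methoxymethoxy)-2,5-bis(3-methylbut-2-enyl)benzaldehyde
Product: 10 racemic 1-[3-methoxy-4-(methoxymethoxy)-2,5-bis(3-methylbut-2-enyl)phenyl]ethanol
Conditions: MeMgBr, THF, 0 °C
Reagents that add atoms: methylmagnesium bromide, C[Mg]Br
Why: Grignard addition to an aryl aldehyde; the carbinol centre forms racemic and is removed by the oxidation in step 8.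

Step 8
Reactants: 10 racemic 1-[3-methoxy-4-(methoxymethoxy)-2,5-bis(3-methylbut-2-enyl)phenyl]ethanol
Product: 11 1-[3-methoxy-4-(methoxymethoxy)-2,5-bis(3-methylbut-2-enyl)phenyl]ethanone
Conditions: Dess–Martin periodinane, NaHCO3, CH2Cl2, 0 °C → rt
Reagents that add atoms: none
Why: Dess–Martin oxidation of a secondary benzylic alcohol under buffered conditions that leave the prenyl alkenes and the acetal untouched.

Step 9
Reactants: 11 1-[3-methoxy-4-(methoxymethoxy)-2,5-bis(3-methylbut-2-enyl)phenyl]ethanone
Product: 13 2-bromo-1-[3-methoxy-4-(methoxymethoxy)-2,5-bis(3-methylbut-2-enyl)phenyl]ethanone, via silyl enol ether 12 (not isolated)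
Conditions: LiN(SiMe3)2, THF, −78 °C, then TMSCl; NBS, THF, −78 °C
Reagents that add atoms: N-bromosuccinimide, O=C1CCC(=O)N1Br; chlorotrimethylsilane, C[Si](C)(C)Cl (its silyl group is in 12 only)
Why: The ketone has a single enolisable position; bromination of the silyl enol ether at −78 °C should be far faster than attack of the bromine source on the trisubstituted alkenes or the arene (α-bromination of a ketone through its silyl enol ether).

Step 10
Reactants: 14 2,4,6-trihydroxybenzaldehyde
Product: 15 2-hydroxy-4,6-bis(methoxymethoxy)benzaldehyde
Conditions: MOMCl (2.1 equiv), i-Pr2NEt, CH2Cl2, 0 °C → rt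
Reagents that add atoms: chloromethyl methyl ether, COCCl
Why: The para hydroxyl and one of the two equivalent ortho hydroxyls are alkylated; the remaining ortho hydroxyl is hydrogen-bonded to the formyl group and reacts last, so the reaction stops at the bis-acetal.

Step 11
Reactants: 13 2-bromo-1-[3-methoxy-4-(methoxymethoxy)-2,5-bis(3-methylbut-2-enyl)phenyl]ethanone; 15 2-hydroxy-4,6-bis(methoxymethoxy)benzaldehyde
Product: 16 2-{2-[3-methoxy-4-(methoxymethoxy)-2,5-bis(3-methylbut-2-enyl)phenyl]-2-oxoethoxy}-4,6-bis(methoxymethoxy)benzaldehyde
Conditions: K2CO3, acetone, rt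
Reagents that add atoms: none
Why: Williamson ether synthesis with a highly reactive α-bromo ketone (SN2); room temperature and a heterogeneous weak base are used so that the product does not go on to a Rap–Stoermer-type aldol condensation.

Step 12
Reactants: 16 2-{2-[3-methoxy-4-(methoxymethoxy)-2,5-bis(3-methylbut-2-enyl)phenyl]-2-oxoethoxy}-4,6-bis(methoxymethoxy)benzaldehyde
Product: 17 racemic 3-hydroxy-3-[3-methoxy-4-(methoxymethoxy)-2,5-bis(3-methylbut-2-enyl)phenyl]-5,7-bis(methoxymethoxy)chroman-4-one
Conditions: 2-(pentafluorophenyl)-6,7-dihydro-5H-pyrrolo[2,1-c][1,2,4]triazol-2-ium tetrafluoroborate (15 mol%), Et3N (15 mol%), toluene, rt → 45 °C, Ar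
Reagents that add atoms: none
Why: Et3N deprotonates the triazolium salt to the free carbene, which adds to the formyl group of 16; proton transfer gives the Breslow intermediate, the acyl anion equivalent of the ring A aldehyde. Its nucleophilic carbon attacks the tethered aryl ketone to form the C3–C4 bond, and proton transfer with loss of the carbene releases the α-hydroxy ketone 17 and the catalyst. The closest known reaction type is the triazolium-carbene-catalysed intramolecular crossed aldehyde–ketone benzoin cyclisation of 2-(2-oxoalkoxy)benzaldehydes to 3-hydroxychroman-4-ones. Ring C closes in a 6-exo-trig mode, the ketone C=O lying outside the forming six-membered ring. The C3 carbinol stereocentre forms racemic because the catalyst is achiral, and no control is needed since step 13 makes C3 trigonal. The step needs the aldehyde as donor and the ketone as acceptor: only the formyl carbon has the hydrogen required for the Breslow intermediate, the tether holds the ketone at six-ring distance, and the two ortho oxygens disfavour intermolecular aldehyde–aldehyde coupling. The competing base-induced aldol closure of the O–CH2–C(=O) methylene onto the aldehyde is held back by using only a catalytic amount of a weak amine in a non-polar solvent; the compact, electron-poor N-pentafluorophenyl triazolium is acidic enough for that base and small enough to reach the doubly ortho-substituted aldehyde. Prenyl alkenes and acetals are inert to the carbene.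

Step 13
Reactants: 17 racemic 3-hydroxy-3-[3-methoxy-4-(methoxymethoxy)-2,5-bis(3-methylbut-2-enyl)phenyl]-5,7-bis(methoxymethoxy)chroman-4-one
Product: 19 3-[3-methoxy-4-(methoxymethoxy)-2,5-bis(3-methylbut-2-enyl)phenyl]-5,7-bis(methoxymethoxy)-4H-chromen-4-one, via sulfamate ester 18 (not isolated)
Conditions: Burgess reagent, THF, rt → 60 °C
Reagents that add atoms: Burgess reagent (methyl N-(triethylammoniosulfonyl)carbamate), COC(=O)[N-]S(=O)(=O)[N+](CC)(CC)CC (its atoms are in 18 only)
Why: Burgess dehydration: the tertiary carbinol forms sulfamate ester 18, which undergoes thermal syn-elimination with one of the two C2 hydrogens, the only β-hydrogens present, so the conjugated chromone is the sole possible alkene. The neutral conditions spare the acetals and prenyl groups.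

Step 14
Reactants: 19 3-[3-methoxy-4-(methoxymethoxy)-2,5-bis(3-methylbut-2-enyl)phenyl]-5,7-bis(methoxymethoxy)-4H-chromen-4-one
Product: 20 5,7-dihydroxy-3-[4-hydroxy-3-methoxy-2,5-bis(3-methylbut-2-enyl)phenyl]-4H-chromen-4-one
Conditions: HCl (about 1 M) in MeOH/THF, 40 °C, stopped as soon as 19 and the partly protected intermediates are consumed
Reagents that add atoms: none
Why: Acid-catalysed acetal exchange transfers the three methoxymethyl groups to methanol as dimethoxymethane; dilute acid and moderate temperature are chosen so that acetal cleavage outruns protonation of the trisubstituted alkenes.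

**Compound list**

1 | 3-bromo-4,5-dihydroxybenzaldehyde | O=Cc1cc(O)c(O)c(Br)c1 | starting material
2 | 3-bromo-5-hydroxy-4-(methoxymethoxy)benzaldehyde | O=Cc1cc(O)c(OCOC)c(Br)c1 | intermediate
3 | 2-methylbut-3-en-2-ol | C=CC(C)(C)O | starting material
4 | tert-butyl 2-methylbut-3-en-2-yl carbonate | C=CC(C)(C)OC(=O)OC(C)(C)C | intermediate
5 | 3-bromo-4-(methoxymethoxy)-5-[(2-methylbut-3-en-2-yl)oxy]benzaldehyde | O=Cc1cc(OC(C)(C)C=C)c(OCOC)c(Br)c1 | intermediate
6 | racemic 3-bromo-4-(methoxymethoxy)-6-(3-methylbut-2-enyl)-5-oxocyclohexa-1,3-diene-1-carbaldehyde | O=CC1=CC(Br)=C(OCOC)C(=O)C1CC=C(C)C | intermediate (not isolated)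
7 | 5-bromo-3-hydroxy-4-(methoxymethoxy)-2-(3-methylbut-2-enyl)benzaldehyde | O=Cc1cc(Br)c(OCOC)c(O)c1CC=C(C)C | intermediate
8 | 5-bromo-3-methoxy-4-(methoxymethoxy)-2-(3-methylbut-2-enyl)benzaldehyde | O=Cc1cc(Br)c(OCOC)c(OC)c1CC=C(C)C | intermediate
9 | 3-methoxy-4-(methoxymethoxy)-2,5-bis(3-methylbut-2-enyl)benzaldehyde | O=Cc1cc(CC=C(C)C)c(OCOC)c(OC)c1CC=C(C)C | intermediate
10 | racemic 1-[3-methoxy-4-(methoxymethoxy)-2,5-bis(3-methylbut-2-enyl)phenyl]ethanol | CC(O)c1cc(CC=C(C)C)c(OCOC)c(OC)c1CC=C(C)C | intermediate
11 | 1-[3-methoxy-4-(methoxymethoxy)-2,5-bis(3-methylbut-2-enyl)phenyl]ethanone | CC(=O)c1cc(CC=C(C)C)c(OCOC)c(OC)c1CC=C(C)C | intermediate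
12 | trimethyl({1-[3-methoxy-4-(methoxymethoxy)-2,5-bis(3-methylbut-2-enyl)phenyl]ethenyl}oxy)silane | C=C(O[Si](C)(C)C)c1cc(CC=C(C)C)c(OCOC)c(OC)c1CC=C(C)C | intermediate (not isolated)
13 | 2-bromo-1-[3-methoxy-4-(methoxymethoxy)-2,5-bis(3-methylbut-2-enyl)phenyl]ethanone | O=C(CBr)c1cc(CC=C(C)C)c(OCOC)c(OC)c1CC=C(C)C | intermediate
14 | 2,4,6-trihydroxybenzaldehyde | O=Cc1c(O)cc(O)cc1O | starting material
15 | 2-hydroxy-4,6-bis(methoxymethoxy)benzaldehyde | O=Cc1c(O)cc(OCOC)cc1OCOC | intermediate
16 | 2-{2-[3-methoxy-4-(methoxymethoxy)-2,5-bis(3-methylbut-2-enyl)phenyl]-2-oxoethoxy}-4,6-bis(methoxymethoxy)benzaldehyde | O=Cc1c(OCC(=O)c2cc(CC=C(C)C)c(OCOC)c(OC)c2CC=C(C)C)cc(OCOC)cc1OCOC | intermediate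
17 | racemic 3-hydroxy-3-[3-methoxy-4-(methoxymethoxy)-2,5-bis(3-methylbut-2-enyl)phenyl]-5,7-bis(methoxymethoxy)chroman-4-one | O=C1c2c(OCOC)cc(OCOC)cc2OCC1(O)c1cc(CC=C(C)C)c(OCOC)c(OC)c1CC=C(C)C | intermediate
18 | triethylammonium salt of racemic methyl N-({3-[3-methoxy-4-(methoxymethoxy)-2,5-bis(3-methylbut-2-enyl)phenyl]-5,7-bis(methoxymethoxy)-4-oxochroman-3-yl}oxysulfonyl)carbamate | O=C1c2c(OCOC)cc(OCOC)cc2OCC1(OS(=O)(=O)[N-]C(=O)OC)c1cc(CC=C(C)C)c(OCOC)c(OC)c1CC=C(C)C.CC[NH+](CC)CC | intermediate (not isolated)
19 | 3-[3-methoxy-4-(methoxymethoxy)-2,5-bis(3-methylbut-2-enyl)phenyl]-5,7-bis(methoxymethoxy)-4H-chromen-4-one | O=c1c(-c2cc(CC=C(C)C)c(OCOC)c(OC)c2CC=C(C)C)coc2cc(OCOC)cc(OCOC)c12 | intermediate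
20 | 5,7-dihydroxy-3-[4-hydroxy-3-methoxy-2,5-bis(3-methylbut-2-enyl)phenyl]-4H-chromen-4-one | COc1c(O)c(CC=C(C)C)cc(-c2coc3cc(O)cc(O)c3c2=O)c1CC=C(C)C | target

**Step count and least certain steps**

Total step count: 14. Longest linear sequence: 12 steps (1 → 2 → 5 → 7 → 8 → 9 → 10 → 11 → 13 → 16 → 17 → 19 → 20); steps 2 and 10 are side branches.

Step 12 (key step). Three things are most likely to go wrong. Addition of the carbene to a formyl group flanked by two ortho oxygens and deactivated by three donor substituents may be slow or reversible. Base-triggered aldol condensation of the aryloxymethyl ketone onto the aldehyde (Rap–Stoermer-type benzofuran formation) may compete. Attack on a ketone whose aryl group carries an ortho prenyl may be sluggish. Fallback: starting from 16, reductive ketyl coupling of the aldehyde and ketone with SmI2 (divalent samarium) in THF, an intramolecular pinacol coupling, would form the same C3–C4 bond and give the diastereomeric 3-[3-methoxy-4-(methoxymethoxy)-2,5-bis(3-methylbut-2-enyl)phenyl]-5,7-bis(methoxymethoxy)chroman-3,4-diol F1. Oxidation of its secondary benzylic C4 carbinol with IBX, which takes 1,2-diols to ketols without C–C cleavage, returns to the route at 17.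

Step 4 (with the ether formation of step 3). The tertiary aryl ether may ionise and lose isoprene instead of rearranging. The branched ether may also isomerise to the linear O-prenyl ether under palladium in step 3, which after rearrangement would put a reverse-prenyl group on C2. Fallback: starting from 2, O-alkylation with allyl bromide (K2CO3, acetone) gives 3-bromo-4-(methoxymethoxy)-5-(prop-2-enyloxy)benzaldehyde F2. Claisen rearrangement at about 185 °C in PhNEt2 gives 5-bromo-3-hydroxy-4-(methoxymethoxy)-2-(prop-2-enyl)benzaldehyde F3; a primary allyl ether cannot lose a diene. Olefin cross-metathesis with 2-methylbut-2-ene (second-generation Grubbs catalyst, (H2IMes)(PCy3)Cl2Ru=CHPh) converts allyl into prenyl and rejoins the route at 7.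

Step 9. The bromine source may attack a prenyl alkene or the electron-rich ring instead of the enol ether, or enol silylation may be incomplete so that bromination occurs elsewhere. Fallback: starting from 9, no electrophilic halogen is used. Chloromethyllithium, generated from ICH2Cl and MeLi·LiBr in the presence of 9 at −78 °C and quenched cold with acetic acid, gives racemic 2-chloro-1-[3-methoxy-4-(methoxymethoxy)-2,5-bis(3-methylbut-2-enyl)phenyl]ethanol F4. Dess–Martin oxidation gives 2-chloro-1-[3-methoxy-4-(methoxymethoxy)-2,5-bis(3-methylbut-2-enyl)phenyl]ethanone F5, which alkylates 15 (K2CO3, catalytic NaI, acetone) and comes back to the route at 16.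

Step 13. The hindered tertiary carbinol may fail to form the sulfamate, or it may ionise to an α-keto benzylic cation that undergoes a 1,2-acyl shift or ketol rearrangement instead of elimination. Fallback: starting from 17, the hydroxyl is removed reductively and the double bond introduced by oxidation. SmI2 (divalent samarium) in THF/MeOH at −78 °C reduces the α-hydroxy ketone to racemic 3-[3-methoxy-4-(methoxymethoxy)-2,5-bis(3-methylbut-2-enyl)phenyl]-5,7-bis(methoxymethoxy)chroman-4-one F6. LiN(SiMe3)2 with TMSCl present at −78 °C gives {3-[3-methoxy-4-(methoxymethoxy)-2,5-bis(3-methylbut-2-enyl)phenyl]-5,7-bis(methoxymethoxy)-2H-chromen-4-yl}oxytrimethylsilane F7. Saegusa–Ito oxidation with Pd(OAc)2 (divalent palladium) in MeCN installs the C2=C3 bond and returns to the route at 19.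

Step 14. Acid may add the freed C4' hydroxyl to the ortho prenyl alkene (2,2-dimethylchroman formation) or add methanol or HCl across the alkenes, and the flanked C4' acetal may cleave slowly. Fallback: starting from 19, the acetals are removed by silyl transfer without Brønsted acid. TMSOTf and 2,2'-bipyridyl in MeCN at 0 °C convert the three aryl acetals into 3-[3-methoxy-2,5-bis(3-methylbut-2-enyl)-4-(trimethylsilyloxy)phenyl]-5,7-bis(trimethylsilyloxy)-4H-chromen-4-one F8, which water hydrolyses on work-up to 20.

**Further compounds**

F1 | step 12 | 3-[3-methoxy-4-(methoxymethoxy)-2,5-bis(3-methylbut-2-enyl)phenyl]-5,7-bis(methoxymethoxy)chroman-3,4-diol (racemic, mixture of diastereomers) | OC1c2c(OCOC)cc(OCOC)cc2OCC1(O)c1cc(CC=C(C)C)c(OCOC)c(OC)c1CC=C(C)C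
F2 | step 4 | 3-bromo-4-(methoxymethoxy)-5-(prop-2-enyloxy)benzaldehyde | O=Cc1cc(OCC=C)c(OCOC)c(Br)c1
F3 | step 4 | 5-bromo-3-hydroxy-4-(methoxymethoxy)-2-(prop-2-enyl)benzaldehyde | O=Cc1cc(Br)c(OCOC)c(O)c1CC=C
F4 | step 9 | racemic 2-chloro-1-[3-methoxy-4-(methoxymethoxy)-2,5-bis(3-methylbut-2-enyl)phenyl]ethanol | OC(CCl)c1cc(CC=C(C)C)c(OCOC)c(OC)c1CC=C(C)C
F5 | step 9 | 2-chloro-1-[3-methoxy-4-(methoxymethoxy)-2,5-bis(3-methylbut-2-enyl)phenyl]ethanone | O=C(CCl)c1cc(CC=C(C)C)c(OCOC)c(OC)c1CC=C(C)C
F6 | step 13 | racemic 3-[3-methoxy-4-(methoxymethoxy)-2,5-bis(3-methylbut-2-enyl)phenyl]-5,7-bis(methoxymethoxy)chroman-4-one | O=C1c2c(OCOC)cc(OCOC)cc2OCC1c1cc(CC=C(C)C)c(OCOC)c(OC)c1CC=C(C)C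
F7 | step 13 | {3-[3-methoxy-4-(methoxymethoxy)-2,5-bis(3-methylbut-2-enyl)phenyl]-5,7-bis(methoxymethoxy)-2H-chromen-4-yl}oxytrimethylsilane | C[Si](C)(C)OC1=C(c2cc(CC=C(C)C)c(OCOC)c(OC)c2CC=C(C)C)COc2cc(OCOC)cc(OCOC)c12
F8 | step 14 | 3-[3-methoxy-2,5-bis(3-methylbut-2-enyl)-4-(trimethylsilyloxy)phenyl]-5,7-bis(trimethylsilyloxy)-4H-chromen-4-one | COc1c(O[Si](C)(C)C)c(CC=C(C)C)cc(-c2coc3cc(O[Si](C)(C)C)cc(O[Si](C)(C)C)c3c2=O)c1CC=C(C)C
A1 | alternative 1 | 3,4-dihydroxy-2,5-bis(3-methylbut-2-enyl)benzaldehyde | O=Cc1cc(CC=C(C)C)c(O)c(O)c1CC=C(C)C
A2 | alternative 1 | 3,4-bis[(2-methylbut-3-en-2-yl)oxy]benzaldehyde | O=Cc1ccc(OC(C)(C)C=C)c(OC(C)(C)C=C)c1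
A3 | alternative 2 | 3-[4-acetoxy-3-methoxy-2,5-bis(3-methylbut-2-enyl)phenyl]-4-oxo-4H-chromene-5,7-diyl diacetate | CC(=O)Oc1cc(OC(C)=O)c2c(c1)occ(-c1cc(CC=C(C)C)c(OC(C)=O)c(OC)c1CC=C(C)C)c2=O
A4 | alternative 2 | 3-[4-acetoxy-2,5-bis(bromomethyl)-3-methoxyphenyl]-4-oxo-4H-chromene-5,7-diyl diacetate | CC(=O)Oc1cc(OC(C)=O)c2c(c1)occ(-c1cc(CBr)c(OC(C)=O)c(OC)c1CBr)c2=O
A5 | alternative 2 | tributyl(2-methylprop-1-enyl)stannane | CCCC[Sn](CCCC)(CCCC)C=C(C)C
A6 | alternative 2 | 3-(4-acetoxy-3-methoxy-2,5-dimethylphenyl)-4-oxo-4H-chromene-5,7-diyl diacetate | CC(=O)Oc1cc(OC(C)=O)c2c(c1)occ(-c1cc(C)c(OC(C)=O)c(OC)c1C)c2=O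
A7 | alternative 3 | 2-[3-methoxy-4-(methoxymethoxy)-2,5-bis(3-methylbut-2-enyl)phenyl]-1-(2,4,6-trihydroxyphenyl)ethanone | O=C(Cc1cc(CC=C(C)C)c(OCOC)c(OC)c1CC=C(C)C)c1c(O)cc(O)cc1O
A8 | alternative 3 | 4-hydroxy-6-{3-[3-methoxy-4-(methoxymethoxy)-2,5-bis(3-methylbut-2-enyl)phenyl]-2-oxopropyl}-2H-pyran-2-one | O=C(Cc1cc(O)cc(=O)o1)Cc1cc(CC=C(C)C)c(OCOC)c(OC)c1CC=C(C)C
A9 | alternative 3 | methyl 8-[3-methoxy-4-(methoxymethoxy)-2,5-bis(3-methylbut-2-enyl)phenyl]-3,5,7-trioxooctanoate | COC(=O)CC(=O)CC(=O)CC(=O)Cc1cc(CC=C(C)C)c(OCOC)c(OC)c1CC=C(C)C
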